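**Plan**
- Retrosynthesis: ring C is opened first at O1–C2 (oxa-Michael). C2=C3 is then cut (Knoevenagel, benzaldehyde) and the C3 ester helper removed, followed by C6–CH2 (Friedel–Crafts with the tetramer alcohol), C8–CH2 (hydroxybenzylation of phloroacetophenone) and the three inner aryl–CH2 bonds of the tetramer (benzyl–aryl Suzuki couplings).
- Forward: the tetramer chain is grown from its far end by three benzyl bromide/arylboronate couplings. Ring A is then filled: monomer at the future C8, selective O-benzylation, tetramer at the future C6. The acetyl group is taken to the tert-butyl β-ketoester and its benzylidene, ring C is closed as the only ring made in the route, and seven benzyl ethers are removed.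
- Enabling feature: O1, C8a, C4a, C4 and C3 are already in a row as a phenol ortho to an aroyl group, and C2 is the benzylidene carbon activated by C4=O and the C3 ester. The future O5 and O7 are benzyl ethers, so the only free OH (between the aroyl carbon and the carbon bearing the monomer) must become O1, which fixes the C6/C8 pattern.
- Stereochemistry: C2 (S) is the only stereocenter. It is set by catalyst control in the ring closure and kept through acidic decarboxylation and neutral hydrogenolysis.

Key step: step 13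

Remark: Bn = benzyl; TB4 = 2-(benzyloxy)-5-{2-(benzyloxy)-5-[2-(benzyloxy)-5-(2-(benzyloxy)benzyl)benzyl]benzyl}benzyl, the tetra-O-benzyl tetramer side chain.
Assumption: the quinidine-derived member of the pseudoenantiomeric thiourea catalyst pair is taken to give the 2S series; if a model cyclization shows the opposite sense, the quinine-derived member is used instead.

**Step 1**
Reactants: 1 2-(benzyloxy)-5-bromobenzaldehyde
Product: 2 [2-(benzyloxy)-5-bromophenyl]methanol
Conditions: NaBH4, MeOH, 0 °C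
Reagents that add atoms: none
Why: Chemoselective borohydride reduction of the aryl aldehyde should leave the aryl bromide and the benzyl ether untouched.

**Step 2**
Reactants: 2 [2-(benzyloxy)-5-bromophenyl]methanol
Product: 3 [2-(benzyloxy)-5-(4,4,5,5-tetramethyl-1,3,2-dioxaborolan-2-yl)phenyl]methanol
Conditions: bis(pinacolato)diboron, PdCl2(dppf) (3 mol %), KOAc, 1,4-dioxane, 85 °C
Reagents that add atoms: bis(pinacolato)diboron, CC1(C)OB(OC1(C)C)B1OC(C)(C)C(C)(C)O1
Why: Miyaura borylation of the aryl bromide tolerates the free benzylic alcohol and places boron para to the benzyloxy group, the position through which every chain link must be made.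

**Step 3**
Reactants: 4 1-(benzyloxy)-2-(bromomethyl)benzene; 3 the boronate building block
Product: 5 {2-(benzyloxy)-5-[2-(benzyloxy)benzyl]phenyl}methanol (dimer alcohol)
Conditions: Pd(PPh3)4 (5 mol %), aq. Na2CO3, DME, 80 °C
Reagents that add atoms: none
Why: Suzuki–Miyaura benzyl–aryl coupling, in which zerovalent palladium inserts quickly into the benzylic C–Br bond, should form the diarylmethane link at the boron-bearing carbon only.

**Step 4**
Reactants: 5 dimer alcohol
Product: 6 1-(benzyloxy)-4-[2-(benzyloxy)benzyl]-2-(bromomethyl)benzene (dimer bromide)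
Conditions: PBr3, CH2Cl2, 0 °C; used without storage
Reagents that add atoms: phosphorus tribromide, BrP(Br)Br
Why: PBr3 converts the primary benzylic alcohol into the bromide under conditions that leave aryl benzyl ethers and the diarylmethane intact.

**Step 5**
Reactants: 6 dimer bromide; 3 the boronate building block
Product: 7 {2-(benzyloxy)-5-[2-(benzyloxy)-5-(2-(benzyloxy)benzyl)benzyl]phenyl}methanol (trimer alcohol)
Conditions: Pd(PPh3)4 (5 mol %), aq. Na2CO3, DME, 80 °C
Reagents that add atoms: none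
Why: The same Suzuki–Miyaura benzyl–aryl coupling as in step 3 should add the next ring with the link ortho to the oxygen of the outer ring and para to that of the new ring.

**Step 6**
Reactants: 7 trimer alcohol
Product: 8 1-(benzyloxy)-4-{2-(benzyloxy)-5-[2-(benzyloxy)benzyl]benzyl}-2-(bromomethyl)benzene (trimer bromide)
Conditions: PBr3, CH2Cl2, 0 °C; used without storage
Reagents that add atoms: phosphorus tribromide, BrP(Br)Br
Why: Bromination of the primary benzylic alcohol as in step 4.

**Step 7**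
Reactants: 8 trimer bromide; 3 the boronate building block
Product: 9 TB4–OH, {2-(benzyloxy)-5-[2-(benzyloxy)-5-{2-(benzyloxy)-5-[2-(benzyloxy)benzyl]benzyl}benzyl]phenyl}methanol (tetramer alcohol)
Conditions: Pd(PPh3)4 (5 mol %), aq. Na2CO3, DME, 80 °C
Reagents that add atoms: none
Why: A third Suzuki–Miyaura benzyl–aryl coupling should complete the chain and leave the benzylic alcohol needed for attachment to ring A.

**Step 8**
Reactants: 10 2',4',6'-trihydroxyacetophenone (threefold excess); 11 2-hydroxybenzyl alcohol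
Product: 12 1-[2,4,6-trihydroxy-3-(2-hydroxybenzyl)phenyl]ethan-1-one
Conditions: anhydrous ZnCl2, 1,4-dioxane, reflux
Reagents that add atoms: none
Why: Lewis-acid-mediated Friedel–Crafts ortho-hydroxybenzylation of the acylphloroglucinol, with loss of water, has no regiochemical issue because C3 and C5 of 10 are equivalent, and the excess of 10 should suppress double alkylation.

**Step 9**
Reactants: 12 the mono-C-benzylated acetophenone
Product: 13 1-{4,6-bis(benzyloxy)-3-[2-(benzyloxy)benzyl]-2-hydroxyphenyl}ethan-1-one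
Conditions: BnBr (3.05 equiv), K2CO3, DMF, rt
Reagents that add atoms: benzyl bromide, BrCc1ccccc1
Why: In this Williamson etherification the OH between the acetyl group and the new benzyl group is chelated to C=O and the most hindered, so it should stay free while the 4-OH, the 6-OH and the side-chain phenol are benzylated.

**Step 10**
Reactants: 13 the tri-O-benzyl acetophenone; 9 tetramer alcohol
Product: 14 1-{4,6-bis(benzyloxy)-3-[2-(benzyloxy)benzyl]-2-hydroxy-5-(TB4)phenyl}ethan-1-one
Conditions: TsOH·H2O (10 mol %), HFIP–CH2Cl2, 0 °C to rt; slow addition of 9 to a twofold excess of 13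
Reagents that add atoms: none
Why: Friedel–Crafts benzylation, in which the ortho-benzyloxy benzylic cation formed from 9 by loss of water is taken by the one free carbon of ring A (ortho to two oxygens, para to the third, meta to the acyl group), which should be far more nucleophilic than any mono-alkoxy ring present.

**Step 11**
Reactants: 14 the hexasubstituted acetophenone
Product: 15 tert-butyl 3-{4,6-bis(benzyloxy)-3-[2-(benzyloxy)benzyl]-2-hydroxy-5-(TB4)phenyl}-3-oxopropanoate
Conditions: LiN(SiMe3)2 (3.3 equiv), THF, −78 °C; Boc2O (1.05 equiv), −78 to 0 °C; 1 M HCl quench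
Reagents that add atoms: di-tert-butyl dicarbonate, CC(C)(C)OC(=O)OC(=O)OC(C)(C)C
Why: Claisen-type C-acylation of the phenoxide/enolate dianion of the methyl ketone should give the β-ketoester, and the tert-butyl ester resists lactonization onto the phenol.

**Step 12**
Reactants: 15 the β-ketoester; 16 benzaldehyde
Product: 17 tert-butyl 2-{4,6-bis(benzyloxy)-3-[2-(benzyloxy)benzyl]-2-hydroxy-5-(TB4)benzoyl}-3-phenylprop-2-enoate (E/Z mixture)
Conditions: piperidine (cat.), AcOH (cat.), 4 Å molecular sieves, toluene, rt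
Reagents that add atoms: none
Why: Knoevenagel condensation under buffered amine catalysis, with loss of water, should give the benzylidene without ring closure, because the 2'-OH is tied up in a hydrogen bond to the ketone.

**Step 13**
Reactants: 17 the benzylidene β-ketoester
Product: 20 (2S)-5,7-bis(benzyloxy)-8-[2-(benzyloxy)benzyl]-2-phenyl-6-(TB4)chroman-4-one, via tert-butyl 4-oxochroman-3-carboxylate 18 (not isolated), via 4-oxochroman-3-carboxylic acid 19 (not isolated)
Conditions: 1-[3,5-bis(trifluoromethyl)phenyl]-3-(9-deoxy-epi-quinidin-9-yl)thiourea (10 mol %), toluene, −25 °C; then TFA, CH2Cl2, 0 °C to rt; then toluene, 50 °C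
Reagents that add atoms: none
Why: The quinuclidine nitrogen of the catalyst acts as a general base on the single free phenol while the thiourea binds the β-ketoester through two hydrogen bonds, so the phenoxide should add to the benzylidene carbon in a 6-endo-trig oxa-Michael closure (O1–C2 bond) and the enolate is protonated at C3. The closest known reaction type is the cinchona thiourea-catalysed intramolecular oxa-Michael addition of 2'-hydroxyaryl alkylidene β-ketoesters followed by acid-mediated loss of the tert-butyl ester, an established catalytic asymmetric entry to flavanones. C2 is the only lasting stereocenter and is set by catalyst control of the face of the benzylidene carbon; the E and Z isomers of 17 should converge because the C3 center is not kept. TFA then cleaves the tert-butyl ester of 18 and acid 19 loses CO2, which removes both the activating group and C3 as a stereocenter. The step needs selectivity between the two oxygens ortho to the aroyl group, and this is secured because the future O5 (and O7) are benzyl ethers, so only the 8-(monomer)/6-(tetramer) flavanone can form. It also needs the uncatalysed racemic closure to be slow, which the phenol–ketone hydrogen bond, the nonpolar solvent and the low temperature should ensure, and the acidic second stage avoids base-induced retro-Michael racemization.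

**Step 14**
Reactants: 20 the hepta-O-benzyl flavanone
Product: 21 sarmentosumin C, (2S)-5,7-dihydroxy-8-(2-hydroxybenzyl)-6-{2-hydroxy-5-[2-hydroxy-5-(2-hydroxy-5-(2-hydroxybenzyl)benzyl)benzyl]benzyl}-2-phenylchroman-4-one
Conditions: H2 (1 atm), 10% Pd/C, EtOAc–MeOH, rt
Reagents that add atoms: none
Why: Hydrogenolysis of the seven aryl benzyl ethers under neutral conditions should free all phenols without touching the diarylmethane links or the base-labile C2 center.

**Compound list**
1 | 2-(benzyloxy)-5-bromobenzaldehyde | O=Cc1cc(Br)ccc1OCc1ccccc1 | starting material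
2 | [2-(benzyloxy)-5-bromophenyl]methanol | OCc1cc(Br)ccc1OCc1ccccc1 | intermediate
3 | [2-(benzyloxy)-5-(4,4,5,5-tetramethyl-1,3,2-dioxaborolan-2-yl)phenyl]methanol | OCc1cc(B2OC(C)(C)C(C)(C)O2)ccc1OCc1ccccc1 | intermediate
4 | 1-(benzyloxy)-2-(bromomethyl)benzene | BrCc1ccccc1OCc1ccccc1 | starting material
5 | {2-(benzyloxy)-5-[2-(benzyloxy)benzyl]phenyl}methanol | OCc1cc(Cc2ccccc2OCc2ccccc2)ccc1OCc1ccccc1 | intermediate
6 | 1-(benzyloxy)-4-[2-(benzyloxy)benzyl]-2-(bromomethyl)benzene | BrCc1cc(Cc2ccccc2OCc2ccccc2)ccc1OCc1ccccc1 | intermediate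
7 | {2-(benzyloxy)-5-[2-(benzyloxy)-5-(2-(benzyloxy)benzyl)benzyl]phenyl}methanol | OCc1cc(Cc2cc(Cc3ccccc3OCc3ccccc3)ccc2OCc2ccccc2)ccc1OCc1ccccc1 | intermediate
8 | 1-(benzyloxy)-4-{2-(benzyloxy)-5-[2-(benzyloxy)benzyl]benzyl}-2-(bromomethyl)benzene (trimer bromide) | BrCc1cc(Cc2cc(Cc3ccccc3OCc3ccccc3)ccc2OCc2ccccc2)ccc1OCc1ccccc1 | intermediate
9 | TB4–OH, {2-(benzyloxy)-5-[2-(benzyloxy)-5-{2-(benzyloxy)-5-[2-(benzyloxy)benzyl]benzyl}benzyl]phenyl}methanol | OCc1cc(Cc2cc(Cc3cc(Cc4ccccc4OCc4ccccc4)ccc3OCc3ccccc3)ccc2OCc2ccccc2)ccc1OCc1ccccc1 | intermediate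
10 | 2',4',6'-trihydroxyacetophenone | CC(=O)c1c(O)cc(O)cc1O | starting material
11 | 2-hydroxybenzyl alcohol | OCc1ccccc1O | starting material
12 | 1-[2,4,6-trihydroxy-3-(2-hydroxybenzyl)phenyl]ethan-1-one | CC(=O)c1c(O)cc(O)c(Cc2ccccc2O)c1O | intermediate
13 | 1-{4,6-bis(benzyloxy)-3-[2-(benzyloxy)benzyl]-2-hydroxyphenyl}ethan-1-one | CC(=O)c1c(OCc2ccccc2)cc(OCc2ccccc2)c(Cc2ccccc2OCc2ccccc2)c1O | intermediate
14 | 1-{4,6-bis(benzyloxy)-3-[2-(benzyloxy)benzyl]-2-hydroxy-5-(TB4)phenyl}ethan-1-one | CC(=O)c1c(OCc2ccccc2)c(Cc2cc(Cc3cc(Cc4cc(Cc5ccccc5OCc5ccccc5)ccc4OCc4ccccc4)ccc3OCc3ccccc3)ccc2OCc2ccccc2)c(OCc2ccccc2)c(Cc2ccccc2OCc2ccccc2)c1O | intermediate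
15 | tert-butyl 3-{4,6-bis(benzyloxy)-3-[2-(benzyloxy)benzyl]-2-hydroxy-5-(TB4)phenyl}-3-oxopropanoate | CC(C)(C)OC(=O)CC(=O)c1c(OCc2ccccc2)c(Cc2cc(Cc3cc(Cc4cc(Cc5ccccc5OCc5ccccc5)ccc4OCc4ccccc4)ccc3OCc3ccccc3)ccc2OCc2ccccc2)c(OCc2ccccc2)c(Cc2ccccc2OCc2ccccc2)c1O | intermediate
16 | benzaldehyde | O=Cc1ccccc1 | starting material
17 | tert-butyl 2-{4,6-bis(benzyloxy)-3-[2-(benzyloxy)benzyl]-2-hydroxy-5-(TB4)benzoyl}-3-phenylprop-2-enoate (E/Z mixture) | CC(C)(C)OC(=O)C(=Cc1ccccc1)C(=O)c1c(OCc2ccccc2)c(Cc2cc(Cc3cc(Cc4cc(Cc5ccccc5OCc5ccccc5)ccc4OCc4ccccc4)ccc3OCc3ccccc3)ccc2OCc2ccccc2)c(OCc2ccccc2)c(Cc2ccccc2OCc2ccccc2)c1O | intermediate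
18 | tert-butyl (2S)-5,7-bis(benzyloxy)-8-[2-(benzyloxy)benzyl]-4-oxo-2-phenyl-6-(TB4)chromane-3-carboxylate (C3 epimers) | O=C1C(C(=O)OC(C)(C)C)[C@@H](c2ccccc2)Oc2c(Cc3ccccc3OCc3ccccc3)c(OCc3ccccc3)c(Cc3cc(Cc4cc(Cc5cc(Cc6ccccc6OCc6ccccc6)ccc5OCc5ccccc5)ccc4OCc4ccccc4)ccc3OCc3ccccc3)c(OCc3ccccc3)c21 | intermediate
19 | (2S)-5,7-bis(benzyloxy)-8-[2-(benzyloxy)benzyl]-4-oxo-2-phenyl-6-(TB4)chromane-3-carboxylic acid (C3 epimers) | O=C1C(C(=O)O)[C@@H](c2ccccc2)Oc2c(Cc3ccccc3OCc3ccccc3)c(OCc3ccccc3)c(Cc3cc(Cc4cc(Cc5cc(Cc6ccccc6OCc6ccccc6)ccc5OCc5ccccc5)ccc4OCc4ccccc4)ccc3OCc3ccccc3)c(OCc3ccccc3)c21 | intermediate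
20 | (2S)-5,7-bis(benzyloxy)-8-[2-(benzyloxy)benzyl]-2-phenyl-6-(TB4)chroman-4-one | O=C1C[C@@H](c2ccccc2)Oc2c(Cc3ccccc3OCc3ccccc3)c(OCc3ccccc3)c(Cc3cc(Cc4cc(Cc5cc(Cc6ccccc6OCc6ccccc6)ccc5OCc5ccccc5)ccc4OCc4ccccc4)ccc3OCc3ccccc3)c(OCc3ccccc3)c21 | intermediate
21 | sarmentosumin C | O=C1C[C@@H](c2ccccc2)Oc2c(Cc3ccccc3O)c(O)c(Cc3cc(Cc4cc(Cc5cc(Cc6ccccc6O)ccc5O)ccc4O)ccc3O)c(O)c21 | target

**Summary**
Total step count: 14. Longest linear sequence: 12 steps (steps 1–7 and 10–14, from compound 1).

**Steps most likely to fail**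

Step 13. Facial control may be weak on the hexasubstituted, twisted aroyl substrate, and the uncatalysed racemic closure may compete during or after the Knoevenagel step. The fallback sets out from 14 and comes back at 20; it sets the stereocenter by C–C instead of C–O bond formation. Condensation of 14 with N,N-dimethylformamide dimethyl acetal (toluene, 100 °C) would give the enaminone (E)-3-(dimethylamino)-1-{4,6-bis(benzyloxy)-3-[2-(benzyloxy)benzyl]-2-hydroxy-5-(TB4)phenyl}prop-2-en-1-one F1. HCl in CH2Cl2 would then close ring C through the same single free phenol, with loss of dimethylamine, to the chromone 5,7-bis(benzyloxy)-8-[2-(benzyloxy)benzyl]-6-(TB4)-4H-chromen-4-one F2. Asymmetric conjugate addition of phenylboronic acid to F2 (Pd(OCOCF3)2, the t-BuPyOX enantiomer that leads to 2S, NH4PF6, water, 1,2-dichloroethane, 60 °C) would then give 20.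

Step 10. The benzylic cation may alkylate the anisole-type rings of its own chain, and acid may scramble the benzyl group already on ring A. The fallback sets out from 13 and 9 and comes back at 14. Iodination of 13 at the one free carbon of ring A (N-iodosuccinimide, cat. TFA, MeCN, 0 °C) would give 1-{4,6-bis(benzyloxy)-3-[2-(benzyloxy)benzyl]-2-hydroxy-5-iodophenyl}ethan-1-one F3. Alcohol 9 would be converted with PBr3 into the tetramer bromide TB4–Br F4, and Zn dust with LiCl in THF would convert this into the benzylic zinc bromide TB4–ZnBr F5. Negishi coupling of F3 with F5 (Pd(OAc)2, SPhos, THF, rt, slow addition so that the free phenol is tolerated) would give 14.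

Step 9. Etherification may take place at the wrong ortho oxygen, which would transpose the C6 and C8 substituents after ring closure. The fallback sets out from 10 and 4 and comes back at 13; the position of the free OH is fixed by the order of events, not by selective etherification. Dibenzylation of 10 (BnBr 2 equiv, K2CO3, DMF) leaves the chelated OH and would give 1-[2,4-bis(benzyloxy)-6-hydroxyphenyl]ethan-1-one F6. Phenol-directed ortho-iodination (benzyltrimethylammonium dichloroiodate, NaHCO3, CH2Cl2–MeOH) would give 1-[4,6-bis(benzyloxy)-2-hydroxy-3-iodophenyl]ethan-1-one F7. Bromide 4 with Zn dust and LiCl in THF would give 2-(benzyloxy)benzylzinc bromide F8, and Negishi coupling of F7 with F8 (Pd(OAc)2, SPhos, THF, rt) would give 13.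

**Further compounds**
F1 | step 13 | (E)-3-(dimethylamino)-1-{4,6-bis(benzyloxy)-3-[2-(benzyloxy)benzyl]-2-hydroxy-5-(TB4)phenyl}prop-2-en-1-one | CN(C)/C=C/C(=O)c1c(OCc2ccccc2)c(Cc2cc(Cc3cc(Cc4cc(Cc5ccccc5OCc5ccccc5)ccc4OCc4ccccc4)ccc3OCc3ccccc3)ccc2OCc2ccccc2)c(OCc2ccccc2)c(Cc2ccccc2OCc2ccccc2)c1O
F2 | step 13 | 5,7-bis(benzyloxy)-8-[2-(benzyloxy)benzyl]-6-(TB4)-4H-chromen-4-one | O=c1ccoc2c(Cc3ccccc3OCc3ccccc3)c(OCc3ccccc3)c(Cc3cc(Cc4cc(Cc5cc(Cc6ccccc6OCc6ccccc6)ccc5OCc5ccccc5)ccc4OCc4ccccc4)ccc3OCc3ccccc3)c(OCc3ccccc3)c12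
F3 | step 10 | 1-{4,6-bis(benzyloxy)-3-[2-(benzyloxy)benzyl]-2-hydroxy-5-iodophenyl}ethan-1-one | CC(=O)c1c(OCc2ccccc2)c(I)c(OCc2ccccc2)c(Cc2ccccc2OCc2ccccc2)c1O
F4 | step 10 | TB4–Br, tetramer benzyl bromide | BrCc1cc(Cc2cc(Cc3cc(Cc4ccccc4OCc4ccccc4)ccc3OCc3ccccc3)ccc2OCc2ccccc2)ccc1OCc1ccccc1
F5 | step 10 | TB4–ZnBr, tetramer benzylzinc bromide | Br[Zn]Cc1cc(Cc2cc(Cc3cc(Cc4ccccc4OCc4ccccc4)ccc3OCc3ccccc3)ccc2OCc2ccccc2)ccc1OCc1ccccc1
F6 | step 9 | 1-[2,4-bis(benzyloxy)-6-hydroxyphenyl]ethan-1-one | CC(=O)c1c(O)cc(OCc2ccccc2)cc1OCc1ccccc1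
F7 | step 9 | 1-[4,6-bis(benzyloxy)-2-hydroxy-3-iodophenyl]ethan-1-one | CC(=O)c1c(OCc2ccccc2)cc(OCc2ccccc2)c(I)c1O
F8 | step 9 | 2-(benzyloxy)benzylzinc bromide | Br[Zn]Cc1ccccc1OCc1ccccc1
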